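## Structural features

The target is an isoflavone. Benzene ring A (C4a, C5 to C8, C8a) is fused to the γ-pyrone ring C (O1, C2, C3, C4), and benzene ring B (C1' to C6') is attached at C3. There is no stereocentre, and the two prenyl alkenes are trisubstituted with geminal methyl groups, so the target has no configurational issue.

Ring A carries OH at C5 and C7 with a prenyl group on C6 between them. Ring B carries OH at C2' and C4' with a prenyl group on C3' between them. Read outward from ring C, both benzene rings show the same run of atoms: junction carbon (C4a or C1'), C–OH (C5 or C2'), C–prenyl (C6 or C3'), C–OH (C7 or C4'), C–H (C8 or C5'). The key step exploits this repeat, because the sequence C(OH)–C(R)–C(OR')–CH is exactly what a ketene and an ynol ether R–C≡C–OR' leave behind in a benzannulation.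

The real difficulty is regiochemical. C6 must be distinguished from C8 and C3' from C5'. Each prenyl group sits in the most crowded site, between two oxygens. The C3–C1' bond is flanked by C4=O and the 2'-oxygen.

The fragile groups are these:
- Each prenyl alkene is ortho to two phenols, so it closes to a dimethylchroman under acid and is attacked by electrophilic oxidants.
- The 2'-OH can add to C2 under base.
- The pyrone is opened by hard nucleophiles.

The last operations should therefore be neutral.

## Logic of the disconnections

**19 to 18.** The O7–Si and O4'–Si bonds are cut. These silyl groups are not added for protection; they arrive with the alkyne of the key step. The 5-OH and 2'-OH are already free in 18. The gain is an end game with a single buffered fluoride treatment and no acid near the prenyl groups. The forward step must keep the 2'-phenoxide from adding to C2, so the fluoride has to be buffered.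

**18 to 15 and two molecules of 6 (key disconnection).**
- In ring A the bonds C4a–C5, C5–C6 and C7–C8 are cut. In ring B the bonds C1'–C2', C2'–C3' and C4'–C5' are cut.
- C6/C7 and C3'/C4' return to the two alkyne carbons of 6. C5 and C2' return to ketone carbonyl carbons. C8 and C5' return to diazo carbons, which a 1,2-shift joins to C8a and C6' in the forward direction.
- The cut is made here because both rings contain the same O–C(prenyl)–O–CH run, so a single reagent can deliver both. The polarity of 6 places each prenyl group between two oxygens with no choice left between C6/C8 or C3'/C5'.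
- The gain is the largest available: both arenes, both prenyl groups and all four phenolic oxygens disappear, and a C43 compound becomes a C11 pyrone and two copies of one C16 alkyne.
- The forward step must form two ketenes cleanly. Each ketene must choose the alkyne of 6 over the prenyl alkenes, and each arm must pass two electrocyclic reactions.

**15 to 13.** The two C=N2 bonds are cut. Acylation of diazomethane is not an option for the unsaturated arm, because the dipole adds to conjugated alkenes. Both arms are therefore traced back to methyl ketones, which one diazo-transfer operation treats alike. The gain is a stable, symmetrically functionalised diketone. The forward step needs double kinetic enolisation without attack on ring C.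

**13 to 11 and 12.** The bond between C3 and the vinyl carbon that becomes C1' is cut. This is the future C3–C1' bond. It is made as an unhindered vinyl–vinyl bond before ring B exists, instead of as a hindered heteroaryl–aryl bond next to the 2'-oxygen. The E geometry needed later comes from syn insertion and syn elimination. The forward step needs a base mild enough for the pyrone.

**11 to 8 and 9.** The C8a–C4a bond (acylation of a methyl ketone enolate) and the O1–C2 bond (displacement of the amine) are cut. Ring C is thereby reduced to two commercial-type four- and three-carbon pieces. The halogen on C3 and the acetyl group on C8a are placed by construction, not by selective substitution of a pyrone. The forward step needs a crossed condensation with a hindered, non-enolisable ester, followed by acid closure without loss of bromine.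

**8 to 7.** The C–Br bond is cut at the nucleophilic α-carbon of the push–pull alkene. The forward step is a simple electrophilic substitution.

**6 to 3, and 3 to 1 and 2.** The O–Si and alkyne C–O bonds are cut first, then the bond between the prenyl CH2 and the alkyne carbon. This leaves only commercial C5 and C2 pieces. The forward steps need substitution at the primary end of the allyl system and oxygen transfer to an acetylide that leaves the alkene alone.

## Other disconnections considered

**Alternative 1:** cut C3–C1' between finished rings. This is the first idea that comes to mind.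
- The forward key step is a Suzuki–Miyaura coupling of the 3-iodochromone A1 with the boronic acid A2 to give the tetra-acetal A3, followed by acid unmasking.
- The coupling does not touch the real problem. Each arene must be prenylated separately between two oxygens.
- A1 further requires the two ortho oxygens of a phloroglucinol ketone to be distinguished before ring C is closed, otherwise C6 and C8 are scrambled.
- A2 is an electron-rich, ortho-oxygenated boronic acid and is prone to protodeboronation.
- A3 needs four acetals removed by acid next to two prenyl groups.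
- The count is about a dozen operations, against eight in the chosen plan.

**Alternative 2:** cut C4–C4a, closing ring C at carbon instead of at oxygen.
- The forward key step is intramolecular acylation of the symmetric ring A ether in the acrylic acid A4, which would give A3.
- The local symmetry of the 4-prenylphloroglucinol ether removes the C6/C8 question, and this is a real merit.
- The preferred alkene geometry, however, places the aryloxy group trans to the carboxyl group, so only cationic activation can bring the reacting centres together.
- Under such activation the 2'-oxygen sits in a five-membered relation to the acyl carbon, and an acetal protecting group there can be lost by lactonisation.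
- Both prenyl groups must also survive an electrophilic step and a final acid step.
- Both arenes still need their own prenylation, and the count is nine to ten steps.

**Alternative 3:** cut C3–C1' by way of a 1,2-aryl shift, the biomimetic route.
- The forward key step is oxidative rearrangement of the chalcone A5 with Tl(NO3)3 (trivalent thallium) or PhI(OAc)2, then closure to A3.
- These oxidants are alkene electrophiles, and the two trisubstituted prenyl alkenes are more nucleophilic than the enone, so chemoselectivity runs against the plan unless the prenyl groups are masked.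
- A5 also inherits the same ring A regiochemical problem as A1 and the same acid end game.
- It would be longer than the chosen plan.

Key step: step 7

Remark on numbering: isoflavone numbering is used for ring C in all intermediates. Pyran positions 2, 3, 4, 5 and 6 of 11, 13 and 15 are the future C8a, C4a, C4, C3 and C2.

Assumption: 17 forms as a mixture of diastereomers. Its two sp3 centres are lost on aromatisation, so its SMILES carries no configuration at these centres.

## Steps

Step 1
Reactants: 1 1-bromo-3-methylbut-2-ene (prenyl bromide); 2 ethynylmagnesium bromide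
Product: 3 5-methylhex-4-en-1-yne
Conditions: CuCl (5 mol %), THF, 0 °C to rt
Reagents that add atoms: none
Why: Copper-catalysed allylic substitution of an alkynyl Grignard reagent; attack at the unhindered primary terminus is favoured over the tertiary end, which should give the skipped enyne.

Step 2
Reactants: 3 5-methylhex-4-en-1-yne
Product: 6 triisopropyl[(5-methylhex-4-en-1-yn-1-yl)oxy]silane, via lithium acetylide 4 (not isolated), via lithium ynolate 5 (not isolated)
Conditions: n-BuLi, THF, −78 °C; t-BuOOLi (from t-BuOOH and LiN(SiMe3)2), −78 to 0 °C; i-Pr3SiOTf, −78 to 0 °C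
Reagents that add atoms: tert-butyl hydroperoxide CC(C)(C)OO (the ynolate oxygen); triisopropylsilyl trifluoromethanesulfonate CC(C)[Si](C(C)C)(C(C)C)OS(=O)(=O)C(F)(F)F; n-butyllithium [Li]CCCC (lithium of 4 and 5 only)
Why: Oxidation of a lithium acetylide by a lithium alkyl peroxide transfers oxygen to carbon and gives the ynolate, which a bulky silyl triflate traps at oxygen. The anionic peroxide does not epoxidise an unactivated alkene, and one equivalent of base removes only the acetylenic proton.

Step 3
Reactants: 7 (3E)-4-(dimethylamino)but-3-en-2-one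
Product: 8 (3Z)-3-bromo-4-(dimethylamino)but-3-en-2-one
Conditions: N-bromosuccinimide, CH2Cl2, 0 °C
Reagents that add atoms: N-bromosuccinimide O=C1CCC(=O)N1Br
Why: Electrophilic α-halogenation of a push–pull enaminone at its nucleophilic α-carbon, followed by loss of the proton. The amino group stays trans to the acetyl group, so the descriptor changes to Z only through the priority of bromine.

Step 4
Reactants: 8 (3Z)-3-bromo-4-(dimethylamino)but-3-en-2-one; 9 methyl 2,2-dimethoxypropanoate
Product: 11 2-acetyl-5-bromo-4H-pyran-4-one, via enaminodiketone 10 (not isolated)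
Conditions: LiN(SiMe3)2 (2.2 equiv), THF, −78 °C; 9, −78 °C to rt; then 2 M aq. HCl, rt
Reagents that add atoms: water O (oxygen of the acetyl group)
Why: Crossed Claisen condensation of the methyl ketone enolate with a non-enolisable ester that is inductively activated by its two α-alkoxy groups. In acid the enol oxygen adds to the protonated enaminone and dimethylamine leaves (the standard γ-pyrone synthesis from 1-amino-1-ene-3,5-diones), and the same acid unmasks the acetyl group. Bromine ends on the future C3 because it was placed on the enaminone α-carbon.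

Step 5
Reactants: 11 2-acetyl-5-bromo-4H-pyran-4-one; 12 but-3-en-2-one (methyl vinyl ketone)
Product: 13 2-acetyl-5-[(1E)-3-oxobut-1-en-1-yl]-4H-pyran-4-one
Conditions: 12 (3 equiv), Pd(OAc)2 (5 mol %), n-Bu4NCl, NaHCO3, DMF, 60 °C
Reagents that add atoms: none
Why: Heck reaction of an electron-poor α-bromoenone, as known for 3-halochromones and 3-halopyranones. Insertion at the terminal carbon of 12 and syn β-hydride elimination should give the E enone, and hydrogen carbonate is too weak to open the pyrone.

Step 6
Reactants: 13 2-acetyl-5-[(1E)-3-oxobut-1-en-1-yl]-4H-pyran-4-one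
Product: 15 2-(2-diazoacetyl)-5-[(1E)-4-diazo-3-oxobut-1-en-1-yl]-4H-pyran-4-one, via bis(trifluoroacetyl) ketone 14 (not isolated)
Conditions: LiN(SiMe3)2 (2.3 equiv), THF, −78 °C; CF3CO2CH2CF3; 5% aq. HCl work-up; then 4-AcNHC6H4SO2N3, Et3N, H2O, MeCN, rt
Reagents that add atoms: 2,2,2-trifluoroethyl trifluoroacetate O=C(OCC(F)(F)F)C(F)(F)F (trifluoroacetyl groups of 14 only); 4-acetamidobenzenesulfonyl azide CC(=O)Nc1ccc(cc1)S(=O)(=O)N=[N+]=[N-]
Why: Deacylative (detrifluoroacetylative) Regitz diazo transfer, the standard route to α'-diazo enones and heteroaryl diazomethyl ketones from methyl ketones. Both methyl groups are the only acidic sites, each is activated as a trifluoroacetyl diketone, and each then exchanges the activating group for N2. The hindered amide base and low temperature should spare ring C.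

Step 7
Reactants: 15 2-(2-diazoacetyl)-5-[(1E)-4-diazo-3-oxobut-1-en-1-yl]-4H-pyran-4-one; 6 triisopropyl[(5-methylhex-4-en-1-yn-1-yl)oxy]silane (two molecules enter the product)
Product: 18 5-hydroxy-3-{2-hydroxy-3-(3-methylbut-2-en-1-yl)-4-[(triisopropylsilyl)oxy]phenyl}-6-(3-methylbut-2-en-1-yl)-7-[(triisopropylsilyl)oxy]-4H-chromen-4-one, via bis-ketene 16 (not isolated), via bis-cyclobutenone 17 (not isolated)
Conditions: 6 (3 equiv), hν (300–350 nm), ClCH2CH2Cl, rt; then 80 °C
Reagents that add atoms: none
Why: Danheiser benzannulation in its diazoketone form, run on both arms of 15 at once. Light expels N2 from each s-cis diazoketone with a concerted 1,2-shift (Wolff rearrangement) and gives 16, in which the ketene of arm A is conjugated with the C8a=C4a double bond of the pyrone and that of arm B with the E alkene on C3. Each ketene adds 6 in a polarity-controlled [2+2] step, the electrophilic ketene carbonyl carbon binding the nucleophilic prenyl-bearing alkyne carbon and the ketene α-carbon binding the silyloxy-bearing carbon, so both four-membered rings of 17 hold the sequence C=O, C-prenyl, C-OSi. On heating (or already under the lamp) each cyclobutenone opens by a reversible conrotatory four-electron electrocyclic reaction to a dienylketene, and only the isomer with the pyrone (arm A) or the alkenyl group (arm B) turned inward reacts further. Ring A closes by a disrotatory six-electron electrocyclisation that forms C4a–C5 at the only position next to C8a, ring B closes in the same mode by forming C1'–C2', and enolisation of the two cyclohexadienones gives the phenols at C5 and C2'. No stereocentre remains, since the two sp3 centres of 17 are lost on aromatisation. The step needs three selectivities: the orientation of the [2+2] step, secured by the donor oxygen of 6; the preference of the ketenes for the ynol ether over the prenyl alkenes and the pyrone, secured by the much higher nucleophilicity and the excess of 6; and retention of the E alkene, secured by fast trapping of the ketene. The closest known cases are the same annulation of alkenyl and of heteroaryl diazomethyl ketones with triisopropylsilyloxyalkynes, which give resorcinol monosilyl ethers with the alkyne substituent between the two oxygens; the γ-pyrone as alkene partner and the twofold mode are the extensions made here.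

Step 8
Reactants: 18 5-hydroxy-3-{2-hydroxy-3-(3-methylbut-2-en-1-yl)-4-[(triisopropylsilyl)oxy]phenyl}-6-(3-methylbut-2-en-1-yl)-7-[(triisopropylsilyl)oxy]-4H-chromen-4-one
Product: 19 3-[2,4-dihydroxy-3-(3-methylbut-2-en-1-yl)phenyl]-5,7-dihydroxy-6-(3-methylbut-2-en-1-yl)-4H-chromen-4-one
Conditions: n-Bu4NF, AcOH (1:1, 2.2 equiv each), THF, 0 °C
Reagents that add atoms: none
Why: Fluoride cleavage of aryl silyl ethers. The acetic acid buffer protonates the phenoxides as they form, so neither acid-induced chroman formation nor addition of the 2'-phenoxide to C2 should intervene.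

## Compound list

1 | 1-bromo-3-methylbut-2-ene | CC(C)=CCBr | starting material
2 | ethynylmagnesium bromide | C#C[Mg]Br | starting material
3 | 5-methylhex-4-en-1-yne | C#CCC=C(C)C | intermediate
4 | (5-methylhex-4-en-1-yn-1-yl)lithium | [Li]C#CCC=C(C)C | intermediate
5 | lithium 5-methylhex-4-en-1-yn-1-olate | [Li]OC#CCC=C(C)C | intermediate
6 | triisopropyl[(5-methylhex-4-en-1-yn-1-yl)oxy]silane | CC(C)=CCC#CO[Si](C(C)C)(C(C)C)C(C)C | intermediate
7 | (3E)-4-(dimethylamino)but-3-en-2-one | CC(=O)/C=C/N(C)C | starting material
8 | (3Z)-3-bromo-4-(dimethylamino)but-3-en-2-one | CC(=O)/C(Br)=C/N(C)C | intermediate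
9 | methyl 2,2-dimethoxypropanoate | COC(=O)C(C)(OC)OC | starting material
10 | (1Z)-2-bromo-1-(dimethylamino)-6,6-dimethoxyhept-1-ene-3,5-dione | CN(C)/C=C(Br)/C(=O)CC(=O)C(C)(OC)OC | intermediate
11 | 2-acetyl-5-bromo-4H-pyran-4-one | CC(=O)C1=CC(=O)C(Br)=CO1 | intermediate
12 | but-3-en-2-one | C=CC(C)=O | starting material
13 | 2-acetyl-5-[(1E)-3-oxobut-1-en-1-yl]-4H-pyran-4-one | CC(=O)C1=CC(=O)C(/C=C/C(C)=O)=CO1 | intermediate
14 | 4,4,4-trifluoro-1-{4-oxo-5-[(1E)-6,6,6-trifluoro-3,5-dioxohex-1-en-1-yl]-4H-pyran-2-yl}butane-1,3-dione | O=C(CC(=O)C(F)(F)F)C1=CC(=O)C(/C=C/C(=O)CC(=O)C(F)(F)F)=CO1 | intermediate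
15 | 2-(2-diazoacetyl)-5-[(1E)-4-diazo-3-oxobut-1-en-1-yl]-4H-pyran-4-one | [N-]=[N+]=CC(=O)C1=CC(=O)C(/C=C/C(=O)C=[N+]=[N-])=CO1 | intermediate
16 | 2-(2-oxoethenyl)-5-[(1E)-4-oxobuta-1,3-dien-1-yl]-4H-pyran-4-one | O=C=CC1=CC(=O)C(/C=C/C=C=O)=CO1 | intermediate
17 | 2-[3-(3-methylbut-2-en-1-yl)-4-oxo-2-(triisopropylsilyloxy)cyclobut-2-en-1-yl]-5-{(1E)-2-[3-(3-methylbut-2-en-1-yl)-4-oxo-2-(triisopropylsilyloxy)cyclobut-2-en-1-yl]ethenyl}-4H-pyran-4-one (mixture of diastereomers) | O=C1C(CC=C(C)C)=C(O[Si](C(C)C)(C(C)C)C(C)C)C1C2=CC(=O)C(/C=C/C3C(=O)C(CC=C(C)C)=C3O[Si](C(C)C)(C(C)C)C(C)C)=CO2 | intermediate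
18 | 5-hydroxy-3-{2-hydroxy-3-(3-methylbut-2-en-1-yl)-4-[(triisopropylsilyl)oxy]phenyl}-6-(3-methylbut-2-en-1-yl)-7-[(triisopropylsilyl)oxy]-4H-chromen-4-one | CC(C)=CCc1c(O[Si](C(C)C)(C(C)C)C(C)C)ccc(-c2coc3cc(O[Si](C(C)C)(C(C)C)C(C)C)c(CC=C(C)C)c(O)c3c2=O)c1O | intermediate
19 | 3-[2,4-dihydroxy-3-(3-methylbut-2-en-1-yl)phenyl]-5,7-dihydroxy-6-(3-methylbut-2-en-1-yl)-4H-chromen-4-one | CC(C)=CCc1c(O)ccc(-c2coc3cc(O)c(CC=C(C)C)c(O)c3c2=O)c1O | target

## Step count and least certain steps

Total step count: 8. Longest linear sequence: 6 steps (steps 3, 4, 5, 6, 7, 8). The branch to 6 (steps 1 and 2) joins at step 7.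

**Step 7 (key step).**
- Risk: the most likely failure is loss of material, because two Wolff rearrangements, two cycloadditions and four electrocyclic reactions must all succeed in one molecule.
- Prolonged irradiation may excite the pyrone chromophore.
- The alkene of arm B may isomerise from E to Z, after which its ketene can close onto C2 of the pyrone instead of meeting 6.
- Phenol formed early may capture ketene formed late.
- Fallback (from 11, back at 18): the two annulations are run one after the other, so that each concerns one ketene only.
  - The single methyl ketone of 11 is taken through the sequence of step 6, by way of 1-(5-bromo-4-oxo-4H-pyran-2-yl)-4,4,4-trifluorobutane-1,3-dione F1, to 5-bromo-2-(2-diazoacetyl)-4H-pyran-4-one F2.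
  - Irradiation of F2 with 6 and heating proceeds through the ketene 5-bromo-2-(2-oxoethenyl)-4H-pyran-4-one F3 and the cyclobutenone F4. This builds ring A alone and should give 3-bromo-5-hydroxy-6-(3-methylbut-2-en-1-yl)-7-(triisopropylsilyloxy)-4H-chromen-4-one F5.
  - A Heck reaction of F5 with 12, as in step 5, leads to the enone F6.
  - Diazo transfer, with one further equivalent of base for the chelated 5-OH, leads through the trifluoroacetyl diketone F7 to the diazoketone F8.
  - A second benzannulation with 6 passes through the ketene F9 and the cyclobutenone F10, builds ring B and returns to 18.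

**Step 6.**
- Risk: the most likely failure is attack of the enolates or of the amide base on ring C and on the enone (conjugate addition, ring opening). Activation may also stop at one arm, because 13 carries three acceptor systems.
- Fallback (from 13, back at 15): strong base is avoided altogether.
  - Riley oxidation of both methyl ketones with SeO2 (aqueous dioxane, heat) should give the bis-glyoxal F11.
  - Condensation at the two aldehyde groups with 4-methylbenzenesulfonohydrazide gives the bis(tosylhydrazone) F12.
  - Triethylamine in CH2Cl2 expels sulfinate from each arm (Bamford–Stevens-type elimination) to give 15.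

**Step 4.**
- Risk: the most likely failure is slow acylation by the hindered ester 9, so that the enolate of 8 condenses with itself. Bromine may also be lost by protonation at the bromine-bearing carbon during the acid closure.
- Fallback (from 8, back at 11): the acyl partner is changed to the far more electrophilic diethyl oxalate, and the acetyl group is built afterwards.
  - Claisen condensation gives ethyl (5Z)-5-bromo-6-(dimethylamino)-2,4-dioxohex-5-enoate F13.
  - Brief acid treatment closes it to ethyl 5-bromo-4-oxo-4H-pyran-2-carboxylate F14.
  - Crossed Claisen condensation with the lithium enolate of tert-butyl acetate at −78 °C gives tert-butyl 3-(5-bromo-4-oxo-4H-pyran-2-yl)-3-oxopropanoate F15.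
  - CF3CO2H in CH2Cl2 removes the tert-butyl group, and decarboxylation gives 11.

**Step 5.**
- Risk: the most likely failures are polymerisation of 12, diversion to the reductive (conjugate-addition type) pathway, and base-induced degradation of the pyrone at 60 °C.
- Fallback (from 11, back at 13): the enone is assembled under neutral conditions.
  - Stille coupling of 11 with tributyl(vinyl)stannane and Pd(PPh3)4 gives 2-acetyl-5-ethenyl-4H-pyran-4-one F16.
  - Cross-metathesis of F16 with 12 using the second-generation Hoveyda–Grubbs catalyst should give the E enone 13.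

## Further compounds

F1 | step 7 | 1-(5-bromo-4-oxo-4H-pyran-2-yl)-4,4,4-trifluorobutane-1,3-dione | O=C(CC(=O)C(F)(F)F)C1=CC(=O)C(Br)=CO1
F2 | step 7 | 5-bromo-2-(2-diazoacetyl)-4H-pyran-4-one | [N-]=[N+]=CC(=O)C1=CC(=O)C(Br)=CO1
F3 | step 7 | 5-bromo-2-(2-oxoethenyl)-4H-pyran-4-one | O=C=CC1=CC(=O)C(Br)=CO1
F4 | step 7 | 5-bromo-2-[3-(3-methylbut-2-en-1-yl)-4-oxo-2-(triisopropylsilyloxy)cyclobut-2-en-1-yl]-4H-pyran-4-one (racemic) | O=C1C(CC=C(C)C)=C(O[Si](C(C)C)(C(C)C)C(C)C)C1C2=CC(=O)C(Br)=CO2
F5 | step 7 | 3-bromo-5-hydroxy-6-(3-methylbut-2-en-1-yl)-7-(triisopropylsilyloxy)-4H-chromen-4-one | CC(C)=CCc1c(O[Si](C(C)C)(C(C)C)C(C)C)cc2occ(Br)c(=O)c2c1O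
F6 | step 7 | 5-hydroxy-6-(3-methylbut-2-en-1-yl)-3-[(1E)-3-oxobut-1-en-1-yl]-7-(triisopropylsilyloxy)-4H-chromen-4-one | CC(=O)/C=C/c1coc2cc(O[Si](C(C)C)(C(C)C)C(C)C)c(CC=C(C)C)c(O)c2c1=O
F7 | step 7 | (5E)-1,1,1-trifluoro-6-[5-hydroxy-6-(3-methylbut-2-en-1-yl)-4-oxo-7-(triisopropylsilyloxy)-4H-chromen-3-yl]hex-5-ene-2,4-dione | O=C(CC(=O)C(F)(F)F)/C=C/c1coc2cc(O[Si](C(C)C)(C(C)C)C(C)C)c(CC=C(C)C)c(O)c2c1=O
F8 | step 7 | 3-[(1E)-4-diazo-3-oxobut-1-en-1-yl]-5-hydroxy-6-(3-methylbut-2-en-1-yl)-7-(triisopropylsilyloxy)-4H-chromen-4-one | [N-]=[N+]=CC(=O)/C=C/c1coc2cc(O[Si](C(C)C)(C(C)C)C(C)C)c(CC=C(C)C)c(O)c2c1=O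
F9 | step 7 | 5-hydroxy-6-(3-methylbut-2-en-1-yl)-3-[(1E)-4-oxobuta-1,3-dien-1-yl]-7-(triisopropylsilyloxy)-4H-chromen-4-one | O=C=C/C=C/c1coc2cc(O[Si](C(C)C)(C(C)C)C(C)C)c(CC=C(C)C)c(O)c2c1=O
F10 | step 7 | 5-hydroxy-6-(3-methylbut-2-en-1-yl)-3-{(1E)-2-[3-(3-methylbut-2-en-1-yl)-4-oxo-2-(triisopropylsilyloxy)cyclobut-2-en-1-yl]ethenyl}-7-(triisopropylsilyloxy)-4H-chromen-4-one (racemic) | O=C1C(CC=C(C)C)=C(O[Si](C(C)C)(C(C)C)C(C)C)C1/C=C/c2coc3cc(O[Si](C(C)C)(C(C)C)C(C)C)c(CC=C(C)C)c(O)c3c2=O
F11 | step 6 | (3E)-2-oxo-4-[6-(oxoacetyl)-4-oxo-4H-pyran-3-yl]but-3-enal | O=CC(=O)C1=CC(=O)C(/C=C/C(=O)C=O)=CO1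
F12 | step 6 | bis(4-methylbenzenesulfonylhydrazone) of F11 at both aldehyde groups (hydrazone geometry immaterial) | Cc1ccc(cc1)S(=O)(=O)NN=CC(=O)C2=CC(=O)C(/C=C/C(=O)C=NNS(=O)(=O)c3ccc(C)cc3)=CO2
F13 | step 4 | ethyl (5Z)-5-bromo-6-(dimethylamino)-2,4-dioxohex-5-enoate | CCOC(=O)C(=O)CC(=O)/C(Br)=C/N(C)C
F14 | step 4 | ethyl 5-bromo-4-oxo-4H-pyran-2-carboxylate | CCOC(=O)C1=CC(=O)C(Br)=CO1
F15 | step 4 | tert-butyl 3-(5-bromo-4-oxo-4H-pyran-2-yl)-3-oxopropanoate | CC(C)(C)OC(=O)CC(=O)C1=CC(=O)C(Br)=CO1
F16 | step 5 | 2-acetyl-5-ethenyl-4H-pyran-4-one | C=CC1=COC(C(C)=O)=CC1=O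
A1 | alternative 1 | 3-iodo-5,7-bis(methoxymethoxy)-6-(3-methylbut-2-en-1-yl)-4H-chromen-4-one | COCOc1cc2occ(I)c(=O)c2c(OCOC)c1CC=C(C)C
A2 | alternative 1 | [2,4-bis(methoxymethoxy)-3-(3-methylbut-2-en-1-yl)phenyl]boronic acid | COCOc1ccc(B(O)O)c(OCOC)c1CC=C(C)C
A3 | alternative 1 | 3-[2,4-bis(methoxymethoxy)-3-(3-methylbut-2-en-1-yl)phenyl]-5,7-bis(methoxymethoxy)-6-(3-methylbut-2-en-1-yl)-4H-chromen-4-one | COCOc1cc2occ(-c3ccc(OCOC)c(CC=C(C)C)c3OCOC)c(=O)c2c(OCOC)c1CC=C(C)C
A4 | alternative 2 | (2Z)-3-[3,5-bis(methoxymethoxy)-4-(3-methylbut-2-en-1-yl)phenoxy]-2-[2,4-bis(methoxymethoxy)-3-(3-methylbut-2-en-1-yl)phenyl]prop-2-enoic acid | OC(=O)/C(=C\Oc1cc(OCOC)c(CC=C(C)C)c(OCOC)c1)c2ccc(OCOC)c(CC=C(C)C)c2OCOC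
A5 | alternative 3 | (2E)-3-[2,4-bis(methoxymethoxy)-3-(3-methylbut-2-en-1-yl)phenyl]-1-[2-hydroxy-4,6-bis(methoxymethoxy)-5-(3-methylbut-2-en-1-yl)phenyl]prop-2-en-1-one | O=C(/C=C/c1ccc(OCOC)c(CC=C(C)C)c1OCOC)c2c(O)cc(OCOC)c(CC=C(C)C)c2OCOC
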